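**Retrosynthetic overview**

- The target is released in one acid operation from a fully protected flavan-4-imine: N-sulfinyl imine to the C4 ketone, three methoxymethyl ethers to the three hydroxyls.
- Ring C of that imine is cut at C2–C3 and at O1–C8a into a ring-A N-sulfinyl ketimine (C3–C4–C4a–C8a, fluorine on C8a) and a ring-B aldehyde (O1=C2); forward, an aza-aldol addition followed in the same flask by SNAr closure, a formal (4+2) annulation.
- Enabling feature: C4 of ring C is α to C3 and is bonded to C4a, ortho to C8a of ring A. One carbonyl-type group at C4, worn as a chiral N-sulfinyl imine, therefore makes C3–H acidic and C8a–F a vinylogous imidoyl fluoride, while C2 is a benzylic carbinol carbon, a latent aldehyde.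
- Ring-A fragment: 4-bromo-3-fluorophenol, directed ortho-metalation and prenylation, Weinreb acylation, sulfinamide condensation. Ring-B fragment: 3,5-dibromo-4-hydroxybenzaldehyde, twofold Stille prenylation.
- Ring order: rings A and B are bought as benzenes; ring C is the only ring formed, in the key step.

Key step: step 9

Assumption: the (R)-sulfinyl group is taken to steer the aza-enolate to the Si face of the ring-B aldehyde (giving 2R); this sense is assigned by analogy, and if a model pair shows the opposite, the equally available (S)-sulfinamide is used, which changes only the descriptor at sulfur.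

**Route**

Step 1
Reactants: 1 4-bromo-3-fluorophenol
Product: 2 1-bromo-2-fluoro-4-(methoxymethoxy)benzene
Conditions: MOMCl, i-Pr2NEt, CH2Cl2, 0 → 23 °C
Reagents that add atoms: chloromethyl methyl ether (MOMCl), COCCl
Why: O-alkylation of the phenol with the α-chloro ether under amine base (Williamson-type etherification) is routine, creates no stereocentre and installs the acetal that later directs the metalation.

Step 2
Reactants: 2 1-bromo-2-fluoro-4-(methoxymethoxy)benzene
Product: 4 1-bromo-2-fluoro-4-(methoxymethoxy)-3-(3-methylbut-2-en-1-yl)benzene, via aryllithium 3 (not isolated)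
Conditions: LiN(i-Pr)2, THF, −78 °C; then CuBr·SMe2 (10 mol %), prenyl bromide, −78 → −40 °C
Reagents that add atoms: 1-bromo-3-methylbut-2-ene (prenyl bromide), CC(C)=CCBr
Why: Directed ortho-metalation should occur at the C–H flanked by fluorine and the acetal oxygen, the most acidic site, without exchange of the bromine by the amide base, and the aryllithium, kept cold enough not to lose LiF, is alkylated at the primary carbon of prenyl bromide under copper catalysis (SN2 allylic substitution); no stereocentre is formed.

Step 3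
Reactants: 5 methyl 2-hydroxyacetate (methyl glycolate)
Product: 6 methyl 2-(methoxymethoxy)acetate
Conditions: MOMCl, i-Pr2NEt, CH2Cl2, 0 → 23 °C
Reagents that add atoms: chloromethyl methyl ether (MOMCl), COCCl
Why: Williamson-type O-alkylation of the primary alcohol gives an ether-type cap on the future C3 oxygen that cannot migrate to a neighbouring alkoxide and that comes off with acid at the end; no stereocentre is formed.

Step 4
Reactants: 6 methyl 2-(methoxymethoxy)acetate
Product: 7 N-methoxy-2-(methoxymethoxy)-N-methylacetamide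
Conditions: MeNHOMe·HCl, i-PrMgCl, THF, −20 → 0 °C
Reagents that add atoms: N,O-dimethylhydroxylamine hydrochloride, CNOC.Cl
Why: The chloromagnesium amide of N,O-dimethylhydroxylamine, made in the flask, should convert the ester into the Weinreb amide at low temperature without touching the acetal; no stereocentre is formed.

Step 5
Reactants: 4 1-bromo-2-fluoro-4-(methoxymethoxy)-3-(3-methylbut-2-en-1-yl)benzene; 7 N-methoxy-2-(methoxymethoxy)-N-methylacetamide
Product: 9 1-[2-fluoro-4-(methoxymethoxy)-3-(3-methylbut-2-en-1-yl)phenyl]-2-(methoxymethoxy)ethan-1-one, via aryllithium 8 (not isolated)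
Conditions: n-BuLi, THF, −78 °C; then 7, −78 → −40 °C; then H2O
Reagents that add atoms: none
Why: Bromine–lithium exchange at −78 °C is faster than any reaction at the fluoride or the allylic positions, and the aryllithium should add only once because the chelated tetrahedral adduct of the Weinreb amide survives until the aqueous quench (Weinreb ketone synthesis); no stereocentre is formed.

Step 6
Reactants: 9 1-[2-fluoro-4-(methoxymethoxy)-3-(3-methylbut-2-en-1-yl)phenyl]-2-(methoxymethoxy)ethan-1-one
Product: 10 (R)-N-{1-[2-fluoro-4-(methoxymethoxy)-3-(3-methylbut-2-en-1-yl)phenyl]-2-(methoxymethoxy)ethylidene}-2-methylpropane-2-sulfinamide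
Conditions: (R)-t-BuS(O)NH2, Ti(OEt)4, THF, 65 °C
Reagents that add atoms: (R)-2-methylpropane-2-sulfinamide, CC(C)(C)[S@@](=O)N
Why: Ti(OEt)4-mediated condensation of a ketone with tert-butanesulfinamide is the standard way to N-sulfinyl ketimines and tolerates ortho-fluoroaryl and α-alkoxy ketones; the sulfur stereocentre is brought in unchanged with the reagent and the C=N geometry stays mobile.

Step 7
Reactants: 11 3,5-dibromo-4-hydroxybenzaldehyde
Product: 12 3,5-dibromo-4-(methoxymethoxy)benzaldehyde
Conditions: MOMCl, i-Pr2NEt, CH2Cl2, 0 → 23 °C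
Reagents that add atoms: chloromethyl methyl ether (MOMCl), COCCl
Why: The acidic, flanked phenol is alkylated by the reactive α-chloro ether under amine base (Williamson-type etherification), which also masks the phenoxide that would otherwise deactivate the aldehyde in the key step; no stereocentre is formed.

Step 8
Reactants: 12 3,5-dibromo-4-(methoxymethoxy)benzaldehyde
Product: 13 4-(methoxymethoxy)-3,5-bis(3-methylbut-2-en-1-yl)benzaldehyde
Conditions: prenylSnBu3 (2.4 equiv), Pd(PPh3)4 (5 mol %), DMF, 90 °C
Reagents that add atoms: tributyl(3-methylbut-2-en-1-yl)stannane, CCCC[Sn](CCCC)(CCCC)CC=C(C)C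
Why: Twofold Stille coupling at the two equivalent C–Br bonds, with transfer of the prenyl group from tin through its α-carbon, should give the linear diprenyl arene while the aldehyde and the acetal stay inert; no stereocentre is formed.

Step 9
Reactants: 10 (R)-N-{1-[2-fluoro-4-(methoxymethoxy)-3-(3-methylbut-2-en-1-yl)phenyl]-2-(methoxymethoxy)ethylidene}-2-methylpropane-2-sulfinamide; 13 4-(methoxymethoxy)-3,5-bis(3-methylbut-2-en-1-yl)benzaldehyde
Product: 17 (R)-N-{(2R,3S)-3,7-bis(methoxymethoxy)-2-[4-(methoxymethoxy)-3,5-bis(3-methylbut-2-en-1-yl)phenyl]-8-(3-methylbut-2-en-1-yl)-2,3-dihydro-4H-chromen-4-ylidene}-2-methylpropane-2-sulfinamide, via lithium aza-enolate 14 (not isolated), via magnesium aza-enolate 15 (not isolated), via magnesium aldolate 16 (not isolated)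
Conditions: LiN(i-Pr)2 (1.1 equiv), THF, −78 °C; MgBr2·OEt2 (1.5 equiv), −78 °C; 13 (1.05 equiv), −78 °C; then DMPU, −78 → 23 °C
Reagents that add atoms: none
Why: Proposed new method: the amide base removes the C3 proton of the ketimine to give the E-configured aza-enolate (methoxymethoxy group anti to nitrogen), which after transmetalation to magnesium adds to the aldehyde through a closed chair transition state (C2–C3), and on warming the alkoxide attacks C8a, ortho to the imine carbon, and expels fluoride by addition–elimination through a Meisenheimer-type aza-enolate (O1–C8a), a formal (4+2) annulation of the C3–C4–C4a–C8a donor–acceptor unit with the O1=C2 carbonyl. The closest known reaction types are the diastereoselective aldol-type addition of N-tert-butanesulfinyl metalloenamines to aldehydes and the SNAr displacement of fluoride ortho to an imine or oxazoline, which have not been joined in one flask or applied to an α-alkoxy ketimine. Ring C closes by a 6-endo-trig addition–elimination at C8a, the C8a=C4a bond of the vinylogous imidoyl fluoride lying inside the new ring. C2 is controlled by the sulfur stereocentre, which differentiates the two chair transition states and so the faces of the aldehyde, and C3 by the E geometry of the aza-enolate, which should give the anti adduct and hence the 2,3-trans ring (the descriptor at C3 reads S only because C4 carries nitrogen at this stage). The step needs ring closure to come before retro-aldol equilibration can erode the kinetic ratio, which the magnesium chelate of the adduct should secure, and it needs the six-membered aryl ether and not a five-membered one, which the methoxymethyl cap on the C3 oxygen secures. Because the auxiliary stays on, any stereoisomer formed alongside is a diastereomer and can be removed by chromatography before the last step.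

Step 10
Reactants: 17 (R)-N-{(2R,3S)-3,7-bis(methoxymethoxy)-2-[4-(methoxymethoxy)-3,5-bis(3-methylbut-2-en-1-yl)phenyl]-8-(3-methylbut-2-en-1-yl)-2,3-dihydro-4H-chromen-4-ylidene}-2-methylpropane-2-sulfinamide
Product: 18 (2R,3R)-3,7-dihydroxy-2-[4-hydroxy-3,5-bis(3-methylbut-2-en-1-yl)phenyl]-8-(3-methylbut-2-en-1-yl)-2,3-dihydro-4H-chromen-4-one
Conditions: 3 M aq. HCl, MeOH, 23 → 40 °C
Reagents that add atoms: water, O
Why: Acid methanolysis should cleave the S–N bond, hydrolyse the resulting N–H ketiminium ion to the C4 ketone and remove the three methoxymethyl acetals by transacetalisation, a deprotection long used for prenylated flavonoids; C2 is not touched, and C3, now α to the ketone, keeps or relaxes to the more stable 2,3-trans arrangement.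

**Compound list**

1 | 4-bromo-3-fluorophenol | Oc1ccc(Br)c(F)c1 | starting material
2 | 1-bromo-2-fluoro-4-(methoxymethoxy)benzene | COCOc1ccc(Br)c(F)c1 | intermediate
3 | [3-bromo-2-fluoro-6-(methoxymethoxy)phenyl]lithium (not isolated) | COCOc1ccc(Br)c(F)c1[Li] | intermediate
4 | 1-bromo-2-fluoro-4-(methoxymethoxy)-3-(3-methylbut-2-en-1-yl)benzene | COCOc1ccc(Br)c(F)c1CC=C(C)C | intermediate
5 | methyl 2-hydroxyacetate | COC(=O)CO | starting material
6 | methyl 2-(methoxymethoxy)acetate | COCOCC(=O)OC | intermediate
7 | N-methoxy-2-(methoxymethoxy)-N-methylacetamide | COCOCC(=O)N(C)OC | intermediate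
8 | [2-fluoro-4-(methoxymethoxy)-3-(3-methylbut-2-en-1-yl)phenyl]lithium (not isolated) | COCOc1ccc([Li])c(F)c1CC=C(C)C | intermediate
9 | 1-[2-fluoro-4-(methoxymethoxy)-3-(3-methylbut-2-en-1-yl)phenyl]-2-(methoxymethoxy)ethan-1-one | COCOCC(=O)c1ccc(OCOC)c(CC=C(C)C)c1F | intermediate
10 | (R)-N-{1-[2-fluoro-4-(methoxymethoxy)-3-(3-methylbut-2-en-1-yl)phenyl]-2-(methoxymethoxy)ethylidene}-2-methylpropane-2-sulfinamide (R at sulfur; C=N geometry mobile) | COCOCC(=N[S@](=O)C(C)(C)C)c1ccc(OCOC)c(CC=C(C)C)c1F | intermediate
11 | 3,5-dibromo-4-hydroxybenzaldehyde | O=Cc1cc(Br)c(O)c(Br)c1 | starting material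
12 | 3,5-dibromo-4-(methoxymethoxy)benzaldehyde | COCOc1c(Br)cc(C=O)cc1Br | intermediate
13 | 4-(methoxymethoxy)-3,5-bis(3-methylbut-2-en-1-yl)benzaldehyde | COCOc1c(CC=C(C)C)cc(C=O)cc1CC=C(C)C | intermediate
14 | lithium {(E)-1-[2-fluoro-4-(methoxymethoxy)-3-(3-methylbut-2-en-1-yl)phenyl]-2-(methoxymethoxy)ethenyl}[(R)-2-methylpropane-2-sulfinyl]azanide (not isolated) | COCO/C=C(/N([Li])[S@](=O)C(C)(C)C)c1ccc(OCOC)c(CC=C(C)C)c1F | intermediate
15 | bromomagnesium {(E)-1-[2-fluoro-4-(methoxymethoxy)-3-(3-methylbut-2-en-1-yl)phenyl]-2-(methoxymethoxy)ethenyl}[(R)-2-methylpropane-2-sulfinyl]azanide (not isolated) | COCO/C=C(/N([Mg]Br)[S@](=O)C(C)(C)C)c1ccc(OCOC)c(CC=C(C)C)c1F | intermediate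
16 | bromomagnesium alkoxide of the anti adduct, (R)-N-{(2S,3R)-1-[2-fluoro-4-(methoxymethoxy)-3-(3-methylbut-2-en-1-yl)phenyl]-3-hydroxy-2-(methoxymethoxy)-3-[4-(methoxymethoxy)-3,5-bis(3-methylbut-2-en-1-yl)phenyl]propylidene}-2-methylpropane-2-sulfinamide (not isolated) | CC(C)=CCc1cc([C@@H](O[Mg]Br)[C@@H](OCOC)C(=N[S@](=O)C(C)(C)C)c2ccc(OCOC)c(CC=C(C)C)c2F)cc(CC=C(C)C)c1OCOC | intermediate
17 | (R)-N-{(2R,3S)-3,7-bis(methoxymethoxy)-2-[4-(methoxymethoxy)-3,5-bis(3-methylbut-2-en-1-yl)phenyl]-8-(3-methylbut-2-en-1-yl)-2,3-dihydro-4H-chromen-4-ylidene}-2-methylpropane-2-sulfinamide (2,3-trans; R at sulfur) | CC(C)=CCc1cc([C@H]2Oc3c(ccc(OCOC)c3CC=C(C)C)C(=N[S@](=O)C(C)(C)C)[C@@H]2OCOC)cc(CC=C(C)C)c1OCOC | intermediate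
18 | (2R,3R)-3,7-dihydroxy-2-[4-hydroxy-3,5-bis(3-methylbut-2-en-1-yl)phenyl]-8-(3-methylbut-2-en-1-yl)-2,3-dihydro-4H-chromen-4-one | CC(C)=CCc1cc([C@H]2Oc3c(ccc(O)c3CC=C(C)C)C(=O)[C@@H]2O)cc(CC=C(C)C)c1O | target

**Step count**

Total steps: 10. Longest linear sequence: 6 steps (steps 1, 2, 5, 6, 9, 10).

**Steps most likely to fail**

1. Step 9 (proposed new method). The ratio of C2 epimers may drift if retro-aldol equilibration of the magnesium alkoxide outpaces ring closure, and the magnesium alkoxide may displace fluoride too slowly. The fallback uses known chemistry and closes ring C through O1–C2 instead; it sets out from aldehyde 13 and comes back at target 18. Commercial 1-(2,4-dihydroxyphenyl)ethan-1-one is C-prenylated between its two oxygens (prenyl bromide, aq. KOH) to 1-[2,4-dihydroxy-3-(3-methylbut-2-en-1-yl)phenyl]ethan-1-one F1. This is capped (MOMCl, i-Pr2NEt) as 1-[2,4-bis(methoxymethoxy)-3-(3-methylbut-2-en-1-yl)phenyl]ethan-1-one F2. Claisen–Schmidt condensation of F2 with 13 (KOH, EtOH) gives (E)-1-[2,4-bis(methoxymethoxy)-3-(3-methylbut-2-en-1-yl)phenyl]-3-[4-(methoxymethoxy)-3,5-bis(3-methylbut-2-en-1-yl)phenyl]prop-2-en-1-one F3. Julia–Colonna epoxidation (poly-L-leucine, urea–hydrogen peroxide, DBU, THF), which attacks only the electron-poor enone double bond and leaves the prenyl groups alone, gives [2,4-bis(methoxymethoxy)-3-(3-methylbut-2-en-1-yl)phenyl]{(2R,3S)-3-[4-(methoxymethoxy)-3,5-bis(3-methylbut-2-en-1-yl)phenyl]oxiran-2-yl}methanone F4. HCl in MeOH then removes the acetals, and the freed 2'-phenol opens the epoxide at the benzylic carbon with inversion, which should give 18.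

2. Step 10. During the acid exposure that the aliphatic acetal at C3 needs, a prenyl double bond may be protonated and captured by the neighbouring freed phenol (chroman formation). The fallback splits the unmasking and avoids protic acid for the acetals; it sets out from 17 and comes back at 18. Brief treatment with dilute aqueous HCl in THF at 0 °C hydrolyses only the sulfinyl imine and gives (2R,3R)-3,7-bis(methoxymethoxy)-2-[4-(methoxymethoxy)-3,5-bis(3-methylbut-2-en-1-yl)phenyl]-8-(3-methylbut-2-en-1-yl)-2,3-dihydro-4H-chromen-4-one F5. The three acetals of F5 are then cleaved by Lewis-acid-assisted thiolysis (ZnBr2, n-PrSH, CH2Cl2, 0 °C), which should give 18.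

3. Step 8. Allylic transposition during transmetalation may give reverse-prenyl isomers, and the reaction may stall after the first coupling. The fallback removes the regiochemical question; it sets out from 12 and comes back at 13. Twofold Stille coupling of 12 with allyltributylstannane (Pd(PPh3)4, DMF, 90 °C) gives 4-(methoxymethoxy)-3,5-di(prop-2-en-1-yl)benzaldehyde F6. Twofold olefin cross-metathesis of F6 with 2-methylbut-2-ene (second-generation Grubbs catalyst, CH2Cl2, 40 °C) converts both allyl groups into prenyl groups, which should give 13.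

**Further compounds**

F1 | step 9 | 1-[2,4-dihydroxy-3-(3-methylbut-2-en-1-yl)phenyl]ethan-1-one | CC(=O)c1ccc(O)c(CC=C(C)C)c1O
F2 | step 9 | 1-[2,4-bis(methoxymethoxy)-3-(3-methylbut-2-en-1-yl)phenyl]ethan-1-one | CC(=O)c1ccc(OCOC)c(CC=C(C)C)c1OCOC
F3 | step 9 | (E)-1-[2,4-bis(methoxymethoxy)-3-(3-methylbut-2-en-1-yl)phenyl]-3-[4-(methoxymethoxy)-3,5-bis(3-methylbut-2-en-1-yl)phenyl]prop-2-en-1-one | COCOc1ccc(C(=O)/C=C/c2cc(CC=C(C)C)c(OCOC)c(CC=C(C)C)c2)c(OCOC)c1CC=C(C)C
F4 | step 9 | [2,4-bis(methoxymethoxy)-3-(3-methylbut-2-en-1-yl)phenyl]{(2R,3S)-3-[4-(methoxymethoxy)-3,5-bis(3-methylbut-2-en-1-yl)phenyl]oxiran-2-yl}methanone | COCOc1ccc(C(=O)[C@@H]2O[C@H]2c3cc(CC=C(C)C)c(OCOC)c(CC=C(C)C)c3)c(OCOC)c1CC=C(C)C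
F5 | step 10 | (2R,3R)-3,7-bis(methoxymethoxy)-2-[4-(methoxymethoxy)-3,5-bis(3-methylbut-2-en-1-yl)phenyl]-8-(3-methylbut-2-en-1-yl)-2,3-dihydro-4H-chromen-4-one | CC(C)=CCc1cc([C@H]2Oc3c(ccc(OCOC)c3CC=C(C)C)C(=O)[C@@H]2OCOC)cc(CC=C(C)C)c1OCOC
F6 | step 8 | 4-(methoxymethoxy)-3,5-di(prop-2-en-1-yl)benzaldehyde | COCOc1c(CC=C)cc(C=O)cc1CC=C
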